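# Euchrenone b1: ring B grown on the chromone by Michael–aldol annulation and aromatised late

## Analysis of the target

Euchrenone b1 (20) is an isoflavone: a 4H-chromen-4-one (benzo ring A fused to pyranone ring C) carrying a 4-hydroxyphenyl ring B at C3. Ring A is fully substituted, with hydroxyls at C5 and C7 and prenyl (3-methylbut-2-enyl) groups at C6 and C8; ring C keeps an unsubstituted C2–H; ring B carries a third prenyl group at C3', ortho to the C4' hydroxyl. There is no stereocentre, and the three alkenes are isopropylidene units without geometry, so the problem is one of regiochemistry and functional-group tolerance. Every prenyl group sits next to a phenol: protic or Lewis acid closes such pairs to 2,2-dimethylchromans, dehydrogenating oxidants and divalent palladium give chromenes, and the trisubstituted alkenes rule out hydrogenolysis, ozone and peracids. C2 of ring C is the β-carbon of a vinylogous ester, which hydroxide and unhindered amines attack with opening of the pyranone, and the C5 hydroxyl is held in a hydrogen bond to the C4 carbonyl. The hard part is to place three C-prenyl groups on two different rings, above all the one on ring B, because ortho-prenylation of a para-substituted phenol competes with O-alkylation and, by the Claisen route, delivers the reversed allyl unit. The strategy rests on the pattern C1' (bond to C3), C3' (prenyl), C4' (oxygen) of ring B, which is that of a 4-substituted 2-alkylcyclohex-2-enone: C4' can be a ketone carbon, C3' its prenyl-bearing α-carbon and C1' the γ-carbon, so ring B can be built on C3 from acyclic pieces and aromatised afterwards.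

## Retrosynthetic reasoning

**20 to 19.** The last cut is at the two O–CH2 bonds of the methoxymethyl acetals on O5 and O7. These phenols must be masked through the amine and enolate chemistry that builds ring B. An acetal is chosen because its removal needs neither hydrogenolysis nor a strong Lewis acid, both of which the prenyl groups would not survive. The forward step has to cleave two aryl acetals faster than any prenyl group cyclises onto its neighbouring phenol.

**19 to 16 to 15.** The aromaticity of ring B is given up: the C5'–C6' unsaturation is removed, which turns the phenol into the cyclohexenone 15 with C4' as ketone and C1' as an sp3 carbon. This is the only redox adjustment the strategy costs. Forward, a selenium substituent is placed at C5' through the kinetic enolate (16), and syn-elimination of its selenoxide 17 gives the cross-conjugated dienone 18, which is the keto tautomer of 19.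

**15 to 9 and 13.** Ring B is cut at C1'–C6' and at C2'=C3'. These are the two bonds of a 1,5-dicarbonyl (Michael) and an enone (aldol) retron. The cut leaves all of rings A and C in the aldehyde 9 and puts the prenyl group on the ketone α-carbon of the vinyl ketone 13. No phenol is ever prenylated on ring B; the position of the prenyl group is fixed by which methylene of 13 can reach the aldehyde in a six-membered transition state. The forward reaction must form the enamine of 9 without amine attack at C2, add once to 13, and close and dehydrate under conditions the pyranone tolerates.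

**13 to 11 to 10.** The vinyl group of 13 is cut at C1=C2, back to the methyl ketone 10 plus one carbon. Forward, that carbon must be attached at the methyl group and not at the internal methylene, so the kinetic enolate of 10 is trapped with a preformed methyleneiminium salt to give the Mannich base 11, whose quaternary salt 12 eliminates.

**9 to 8 to 6 and 7.** The acetaldehyde arm is cut at the C3–CH2 bond, giving the 3-iodochromone 6 and the zinc reagent 7, with the aldehyde masked in 8 as a cyclic acetal. Carrying the arm from the start as a 4-oxobutanoyl group on ring A was rejected: a masked aldehyde does not survive C-acylation of a phloroglucinol, and a non-benzylic ketone closes ring C sluggishly. The iodide comes free of charge with ring closure. An acetal of an aliphatic aldehyde ionises through a secondary oxocarbenium ion and should hydrolyse far faster than the aryl formaldehyde acetals on O5 and O7; a vinyl ether conjugated to ring C would not give that margin.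

**6 to 5 to 4.** Ring C is cut at O1–C2, C2–C3 and C3–I. C2 comes from a formamide acetal that condenses with the acetyl methyl group of 4 to the enaminone 5. An electrophilic iodine source then functionalises C3 and triggers closure by the one hydroxyl that was left free.

**4 to 3 to 1 and 2.** The two acetals are removed, then the two ring–CH2 bonds of the prenyl groups (the future C6 and C8 substituents) are cut, back to 2,4,6-trihydroxyacetophenone 1 and prenyl bromide 2. Prenylation is done at the acetophenone stage because the acyl group blocks one ring carbon and makes the molecule symmetric, so only one di-C-prenyl constitution is possible. Protection of 3 distinguishes the hydroxyls by hydrogen bonding: the chelated one stays free and later becomes O1.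

## Alternatives that were turned down

**Alternative 1:** Ring A is made by a vinylketene–ynol ether (Danheiser) benzannulation, cutting C4a–C5 and C8–C8a. Heating the cyclobutenone A2 with the silyl ynol ether A3 opens A2 to a vinylketene, which adds to the alkyne in a [2+2] sense; a second four-electron ring opening and a 6π closure then give the pentasubstituted phenol A1. In its favour, every substituent of ring A is placed by construction, so there is no statistical C-prenylation, and ring B arrives aromatic with its prenyl group in place. On these two points it is stronger than the chosen route, whose step 1 is unselective and whose ring B needs a late dehydrogenation. Against it, both partners are bespoke. A2 is a 2,4-dialkyl-3-alkoxycyclobutenone with an epimerisable, isomerisation-prone C4–H. A3 needs an ynolate homologation on a chain that already carries the ring-B arene, and that arene still has to be ortho-prenylated, which is the very problem the chosen strategy removes. After the annulation A1 still lacks C2, and needs two different silyl ethers removed, the carbinol oxidised to the C4 ketone and ring C closed. The sequence is therefore clearly longer than the eleven steps proposed here. The chosen route offers in exchange a commercial ring A, known chromone chemistry, and a ring-B prenyl position that follows from ring size alone.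

**Alternative 2:** Ring C is closed by carbene C–H insertion, cutting C2–C3, with C2 taken from the methylene of an ortho methoxymethyl ether. A dirhodium tetracarboxylate catalyst (divalent rhodium) decomposes the α-aryl-α-diazo ketone A5, and the carbenoid at C3 inserts into an O–CH2–O hydrogen six atoms away to give the 2-methoxychromanone A4; loss of methanol would then give the isoflavone. In its favour, the full carbon skeleton is assembled convergently from two aryl halves, a protecting-group carbon becomes a skeletal one, and ring B never changes oxidation level; in convergence it is stronger than the chosen route. Against it, the carbenoid meets three electron-rich trisubstituted alkenes that it can cyclopropanate. The ether oxygen five atoms from the carbene carbon can also form an oxonium ylide, whose 1,2-shift (Stevens type) contracts the ring to a benzofuranone; this is the usual fate of ortho-alkoxyaryl diazo ketones. In addition, A5 requires acylation of a diprenylated, acid-sensitive phloroglucinol and an ortho-prenylated arylacetic acid. The chosen route replaces this chemoselectivity gamble with an annulation whose only competing closures are four-membered.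

**Alternative 3:** Ring A is made by a biomimetic Claisen cyclisation, cutting C4a–C8a. A magnesium alkoxide enolises the 3,5,7-trioxo ester A7, and the C6 carbanion attacks the C1 ester to give the acylphloroglucinol A6 with both prenyl groups already on the chain carbons that become C6 and C8. In its favour, the prenyl groups are installed by C-alkylation of β-dicarbonyl positions, which is more reliable than alkylating an ambident phenoxide, and A6 is a deoxybenzoin one carbon short of the isoflavone; in ring-A regiocontrol it is at least as strong as the chosen route. Against it, A7 is a tautomerising mixture with two stereocentres that is hard to assemble and purify. Poly-β-carbonyl chains also close by aldol and O-acylation (pyrone) pathways in competition with the Claisen mode. The benzylic C8 methylene is a further acidic site. And the ring-B arylacetyl unit again presupposes an ortho-prenylated phenol. The chosen route avoids both the polycarbonyl chain and any phenol prenylation on ring B, at the price of a modest first step and a late aromatisation.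

Key step: step 8

Remark on the chemistry: 7 is taken as the purchasable THF solution; C1' of 14–18 is formed and carried as a racemate (16 and 17 as diastereomer mixtures), because step 10 turns it into an aromatic carbon.

## Route

Step 1
Reactants: 1 2,4,6-trihydroxyacetophenone; 2 1-bromo-3-methylbut-2-ene (prenyl bromide)
Product: 3 1-[2,4,6-trihydroxy-3,5-bis(3-methylbut-2-en-1-yl)phenyl]ethan-1-one
Conditions: 2 (2.1 equiv), 10% aq. KOH, 0 °C
Reagents that add atoms: none
Why: C-alkylation of the ambident acylphloroglucinol anion in water (phenoxide C-prenylation); the acetyl group acidifies the ring and leaves only C3 and C5 open, so a single di-C-prenyl constitution is possible, while O-alkylated and geminally dialkylated by-products are expected and must be removed by chromatography.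

Step 2
Reactants: 3 1-[2,4,6-trihydroxy-3,5-bis(3-methylbut-2-en-1-yl)phenyl]ethan-1-one
Product: 4 1-[2-hydroxy-4,6-bis(methoxymethoxy)-3,5-bis(3-methylbut-2-en-1-yl)phenyl]ethan-1-one
Conditions: MeOCH2Cl (2.3 equiv), i-Pr2NEt, CH2Cl2, 0 °C → rt
Reagents that add atoms: chloromethyl methyl ether, COCCl
Why: Williamson-type acetalisation of the two hydroxyls that are not tied up at a given moment; 3 is symmetric, so protecting the para hydroxyl and either ortho hydroxyl gives the same compound, and the last hydroxyl is held by its hydrogen bond to the ketone and stays free for ring closure.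

Step 3
Reactants: 4 1-[2-hydroxy-4,6-bis(methoxymethoxy)-3,5-bis(3-methylbut-2-en-1-yl)phenyl]ethan-1-one
Product: 6 3-iodo-5,7-bis(methoxymethoxy)-6,8-bis(3-methylbut-2-en-1-yl)-4H-chromen-4-one, via dimethylamino enone 5 (not isolated)
Conditions: Me2NCH(OMe)2, toluene, 90 °C; evaporate; I2 (1.1 equiv), pyridine, CHCl3, 0 °C → rt
Reagents that add atoms: N,N-dimethylformamide dimethyl acetal, COC(OC)N(C)C; iodine, II
Why: Condensation of the methyl ketone with the amide acetal gives the vinylogous amide 5; iodination at its α-carbon makes the β-carbon an iminium carbon that the chelated phenol attacks, and loss of dimethylamine gives the 3-iodochromone (iodine-induced enaminone cyclisation); the enaminone is far more nucleophilic than the prenyl alkenes, and only a slight excess of iodine, buffered by pyridine, is used.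

Step 4
Reactants: 6 3-iodo-5,7-bis(methoxymethoxy)-6,8-bis(3-methylbut-2-en-1-yl)-4H-chromen-4-one; 7 (1,3-dioxolan-2-ylmethyl)zinc bromide
Product: 8 3-(1,3-dioxolan-2-ylmethyl)-5,7-bis(methoxymethoxy)-6,8-bis(3-methylbut-2-en-1-yl)-4H-chromen-4-one
Conditions: 7 (1.5 equiv, THF solution), Pd(OAc)2 (5 mol %), 2-dicyclohexylphosphino-2',6'-dimethoxybiphenyl (10 mol %), THF, 45 °C
Reagents that add atoms: none
Why: Negishi cross-coupling: zerovalent palladium inserts into the C3–I bond of the α-iodoenone, the alkyl group is transferred from zinc and reductive elimination forms C3–CH2; the bulky biarylphosphine speeds reductive elimination ahead of β-elimination from the alkylpalladium, and the acetals, the prenyl groups and the pyranone are inert to the organozinc.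

Step 5
Reactants: 8 3-(1,3-dioxolan-2-ylmethyl)-5,7-bis(methoxymethoxy)-6,8-bis(3-methylbut-2-en-1-yl)-4H-chromen-4-one
Product: 9 2-[5,7-bis(methoxymethoxy)-6,8-bis(3-methylbut-2-en-1-yl)-4-oxo-4H-chromen-3-yl]acetaldehyde
Conditions: pyridinium p-toluenesulfonate (0.2 equiv), acetone/H2O (10:1), 50 °C, stopped at full conversion
Reagents that add atoms: water, O
Why: Acid-catalysed acetal hydrolysis; the dioxolane of an aliphatic aldehyde ionises through a secondary oxocarbenium ion and should react well before the aryl formaldehyde acetals, which must pass through a primary one; 9 is enolisable and is used without storage.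

Step 6
Reactants: 10 6-methylhept-5-en-2-one
Product: 11 1-(dimethylamino)-7-methyloct-6-en-3-one
Conditions: LiN(i-Pr)2 (1.05 equiv), THF, −78 °C; CH2=NMe2+ I−, −78 °C → rt
Reagents that add atoms: N,N-dimethylmethyleneiminium iodide, C=[N+](C)C.[I-]
Why: Regiocontrolled Mannich reaction: deprotonation at −78 °C takes the methyl hydrogens and the preformed iminium ion traps that kinetic enolate, whereas the classical acid-mediated Mannich reaction would go through the more substituted enol and functionalise the internal methylene.

Step 7
Reactants: 11 1-(dimethylamino)-7-methyloct-6-en-3-one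
Product: 13 7-methylocta-1,6-dien-3-one, via quaternary ammonium iodide 12 (not isolated)
Conditions: MeI, Et2O, rt; then aq. NaHCO3, CH2Cl2, rt
Reagents that add atoms: none
Why: Exhaustive N-methylation makes the amine a leaving group and mild base induces E1cB (Hofmann-type) elimination to the vinyl ketone; 13 is volatile and polymerisable, so it is kept as a stabilised solution and used at once.

Step 8
Reactants: 9 2-[5,7-bis(methoxymethoxy)-6,8-bis(3-methylbut-2-en-1-yl)-4-oxo-4H-chromen-3-yl]acetaldehyde; 13 7-methylocta-1,6-dien-3-one
Product: 15 rac-5,7-bis(methoxymethoxy)-6,8-bis(3-methylbut-2-en-1-yl)-3-[3-(3-methylbut-2-en-1-yl)-4-oxocyclohex-2-en-1-yl]-4H-chromen-4-one, via keto aldehyde 14 (not isolated)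
Conditions: 13 (1.5 equiv), (±)-2-[diphenyl(trimethylsilyloxy)methyl]pyrrolidine (20 mol %), PhCO2H (20 mol %), toluene, 0 °C → rt; then (PhCH2)2NH2+ CF3CO2− (0.5 equiv), 50 °C
Reagents that add atoms: none
Why: The hindered pyrrolidine condenses with the unhindered aldehyde of 9 to an enamine whose β-carbon (the future C1') adds to the terminal CH2 of 13 (the future C6'); hydrolysis of the iminium ion returns the catalyst and gives the keto aldehyde 14. Dibenzylammonium trifluoroacetate then enolises the ketone of 14 (as its enamine) at the prenyl-bearing methylene (the future C3'), which attacks the aldehyde carbon (C2'), and E1cB loss of water leaves the C2'=C3' enone. The closest known reaction type is the enamine (Stork-type) annulation of aldehydes with vinyl ketones to 4-substituted cyclohex-2-enones, in its amine-catalysed Michael/aldol form. Ring B closes in a 6-(enolendo)-exo-trig aldol mode; the only other nucleophile–electrophile pairings in 14 (C5' onto the aldehyde, or C1' onto the ketone) would give cyclobutanes, so ring size fixes the constitution of 15 and with it the prenyl group next to the future phenolic carbon. C1' is the one new stereocentre; nothing controls it (racemic catalyst) and nothing needs to, since it becomes an aromatic carbon in step 10. The step needs chemoselectivity for the aldehyde over the electrophilic C2 of ring C, which the bulk and low nucleophilicity of both amines and the 3-substitution of the pyranone should secure, and it needs mono-addition, which the α-branching created by the first Michael event should secure; 13 is used in excess so that the Michael addition outruns self-aldolisation of 9.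

Step 9
Reactants: 15 rac-5,7-bis(methoxymethoxy)-6,8-bis(3-methylbut-2-en-1-yl)-3-[3-(3-methylbut-2-en-1-yl)-4-oxocyclohex-2-en-1-yl]-4H-chromen-4-one
Product: 16 5,7-bis(methoxymethoxy)-6,8-bis(3-methylbut-2-en-1-yl)-3-[3-(3-methylbut-2-en-1-yl)-4-oxo-5-(phenylselanyl)cyclohex-2-en-1-yl]-4H-chromen-4-one (racemic cis/trans mixture)
Conditions: LiN(i-Pr)2 (1.1 equiv), THF, −78 °C; PhSeBr (1.05 equiv), −78 °C, then aq. NH4Cl
Reagents that add atoms: benzeneselenenyl bromide, Br[Se]c1ccccc1
Why: α'-Selenenylation of a kinetic enolate: at −78 °C the amide base removes a C5' hydrogen (cross-conjugated enolate) faster than the γ-hydrogen at C1', and the enolate captures PhSeBr well before that reagent can add to the prenyl alkenes; the diastereomer mixture is of no consequence.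

Step 10
Reactants: 16 5,7-bis(methoxymethoxy)-6,8-bis(3-methylbut-2-en-1-yl)-3-[3-(3-methylbut-2-en-1-yl)-4-oxo-5-(phenylselanyl)cyclohex-2-en-1-yl]-4H-chromen-4-one (racemic cis/trans mixture)
Product: 19 3-[4-hydroxy-3-(3-methylbut-2-en-1-yl)phenyl]-5,7-bis(methoxymethoxy)-6,8-bis(3-methylbut-2-en-1-yl)-4H-chromen-4-one, via selenoxide 17 (not isolated), via cyclohexadienone 18 (not isolated)
Conditions: NaIO4 (1.5 equiv), NaHCO3, THF/MeOH/H2O, 0 °C → rt
Reagents that add atoms: none
Why: Selenoxide syn-elimination: periodate oxidises selenium but not the alkenes and forms no peracid, the α-selenoxide eliminates with a C6' hydrogen at or below room temperature, and the resulting 4H-cyclohexa-2,5-dienone 18 tautomerises at once to the phenol, which removes the C1' stereocentre.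

Step 11
Reactants: 19 3-[4-hydroxy-3-(3-methylbut-2-en-1-yl)phenyl]-5,7-bis(methoxymethoxy)-6,8-bis(3-methylbut-2-en-1-yl)-4H-chromen-4-one
Product: 20 euchrenone b1 (5,7-dihydroxy-3-[4-hydroxy-3-(3-methylbut-2-en-1-yl)phenyl]-6,8-bis(3-methylbut-2-en-1-yl)-4H-chromen-4-one)
Conditions: 3 M aq. HCl, MeOH, 40 °C, short reaction time
Reagents that add atoms: none
Why: Acid-catalysed cleavage of the two aryl methoxymethyl acetals by exchange with methanol; the conditions are kept mild and brief because every liberated phenol has an ortho prenyl group that stronger acid would cyclise to a chroman.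

## Compound list

1 | 2,4,6-trihydroxyacetophenone | CC(=O)c1c(O)cc(O)cc1O | starting material
2 | 1-bromo-3-methylbut-2-ene (prenyl bromide) | CC(C)=CCBr | starting material
3 | 1-[2,4,6-trihydroxy-3,5-bis(3-methylbut-2-en-1-yl)phenyl]ethan-1-one | CC(=O)c1c(O)c(CC=C(C)C)c(O)c(CC=C(C)C)c1O | intermediate
4 | 1-[2-hydroxy-4,6-bis(methoxymethoxy)-3,5-bis(3-methylbut-2-en-1-yl)phenyl]ethan-1-one | CC(=O)c1c(O)c(CC=C(C)C)c(OCOC)c(CC=C(C)C)c1OCOC | intermediate
5 | (E)-3-(dimethylamino)-1-[2-hydroxy-4,6-bis(methoxymethoxy)-3,5-bis(3-methylbut-2-en-1-yl)phenyl]prop-2-en-1-one | CN(C)/C=C/C(=O)c1c(O)c(CC=C(C)C)c(OCOC)c(CC=C(C)C)c1OCOC | intermediate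
6 | 3-iodo-5,7-bis(methoxymethoxy)-6,8-bis(3-methylbut-2-en-1-yl)-4H-chromen-4-one | O=c1c(I)coc2c(CC=C(C)C)c(OCOC)c(CC=C(C)C)c(OCOC)c12 | intermediate
7 | (1,3-dioxolan-2-ylmethyl)zinc bromide | Br[Zn]CC1OCCO1 | starting material
8 | 3-(1,3-dioxolan-2-ylmethyl)-5,7-bis(methoxymethoxy)-6,8-bis(3-methylbut-2-en-1-yl)-4H-chromen-4-one | O=c1c(CC2OCCO2)coc2c(CC=C(C)C)c(OCOC)c(CC=C(C)C)c(OCOC)c12 | intermediate
9 | 2-[5,7-bis(methoxymethoxy)-6,8-bis(3-methylbut-2-en-1-yl)-4-oxo-4H-chromen-3-yl]acetaldehyde | O=CCc1coc2c(CC=C(C)C)c(OCOC)c(CC=C(C)C)c(OCOC)c2c1=O | intermediate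
10 | 6-methylhept-5-en-2-one | CC(=O)CCC=C(C)C | starting material
11 | 1-(dimethylamino)-7-methyloct-6-en-3-one | CN(C)CCC(=O)CCC=C(C)C | intermediate
12 | N,N,N,7-tetramethyl-3-oxooct-6-en-1-aminium iodide | C[N+](C)(C)CCC(=O)CCC=C(C)C.[I-] | intermediate
13 | 7-methylocta-1,6-dien-3-one | C=CC(=O)CCC=C(C)C | intermediate
14 | rac-2-[5,7-bis(methoxymethoxy)-6,8-bis(3-methylbut-2-en-1-yl)-4-oxo-4H-chromen-3-yl]-9-methyl-5-oxodec-8-enal | O=CC(CCC(=O)CCC=C(C)C)c1coc2c(CC=C(C)C)c(OCOC)c(CC=C(C)C)c(OCOC)c2c1=O | intermediate
15 | rac-5,7-bis(methoxymethoxy)-6,8-bis(3-methylbut-2-en-1-yl)-3-[3-(3-methylbut-2-en-1-yl)-4-oxocyclohex-2-en-1-yl]-4H-chromen-4-one | O=C1CCC(c2coc3c(CC=C(C)C)c(OCOC)c(CC=C(C)C)c(OCOC)c3c2=O)C=C1CC=C(C)C | intermediate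
16 | 5,7-bis(methoxymethoxy)-6,8-bis(3-methylbut-2-en-1-yl)-3-[3-(3-methylbut-2-en-1-yl)-4-oxo-5-(phenylselanyl)cyclohex-2-en-1-yl]-4H-chromen-4-one, racemic, cis/trans mixture | O=C1C([Se]c2ccccc2)CC(c2coc3c(CC=C(C)C)c(OCOC)c(CC=C(C)C)c(OCOC)c3c2=O)C=C1CC=C(C)C | intermediate
17 | 5,7-bis(methoxymethoxy)-6,8-bis(3-methylbut-2-en-1-yl)-3-[3-(3-methylbut-2-en-1-yl)-4-oxo-5-(phenylseleninyl)cyclohex-2-en-1-yl]-4H-chromen-4-one, mixture of stereoisomers | O=C1C([Se](=O)c2ccccc2)CC(c2coc3c(CC=C(C)C)c(OCOC)c(CC=C(C)C)c(OCOC)c3c2=O)C=C1CC=C(C)C | intermediate
18 | rac-5,7-bis(methoxymethoxy)-6,8-bis(3-methylbut-2-en-1-yl)-3-[3-(3-methylbut-2-en-1-yl)-4-oxocyclohexa-2,5-dien-1-yl]-4H-chromen-4-one | O=C1C=CC(c2coc3c(CC=C(C)C)c(OCOC)c(CC=C(C)C)c(OCOC)c3c2=O)C=C1CC=C(C)C | intermediate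
19 | 3-[4-hydroxy-3-(3-methylbut-2-en-1-yl)phenyl]-5,7-bis(methoxymethoxy)-6,8-bis(3-methylbut-2-en-1-yl)-4H-chromen-4-one | CC(C)=CCc1cc(-c2coc3c(CC=C(C)C)c(OCOC)c(CC=C(C)C)c(OCOC)c3c2=O)ccc1O | intermediate
20 | euchrenone b1, 5,7-dihydroxy-3-[4-hydroxy-3-(3-methylbut-2-en-1-yl)phenyl]-6,8-bis(3-methylbut-2-en-1-yl)-4H-chromen-4-one (no stereocentre) | CC(C)=CCc1cc(-c2coc3c(CC=C(C)C)c(O)c(CC=C(C)C)c(O)c3c2=O)ccc1O | target

## Step count and least certain steps

Total step count: 11. Longest linear sequence: 9 steps (steps 1–5, then 8–11); steps 6–7 are a two-step side branch.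

**Step 8 (key step).** The most likely failure is self-aldolisation and oligomerisation of the readily enolised aldehyde 9 under amine catalysis, because its enamine is conjugated with ring C and may add to 13 only slowly. Next in likelihood are conjugate addition of the amine at C2 with opening of the pyranone, a second Michael addition, and incomplete dehydration of the aldol. Fallback: set out from 9 and condense it with morpholine (4 Å sieves, toluene, 0 °C) to the isolated enamine (E)-5,7-bis(methoxymethoxy)-6,8-bis(3-methylbut-2-en-1-yl)-3-[2-(morpholin-4-yl)ethenyl]-4H-chromen-4-one F1, so that no free aldehyde is present when C1'–C6' is formed. F1 is then alkylated with 13 in MeCN (stoichiometric Stork enamine addition), and the adduct is hydrolysed and cyclised in buffered AcOH/NaOAc/H2O with gentle warming, passing through 14 and rejoining the route at 15.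

**Step 5.** The acid needed for the dioxolane may also cause loss of the C5 acetal, which lies peri to the carbonyl and is the more labile of the two, and the liberated aldehyde may condense with itself on prolonged exposure. Fallback without any acid: set out from 6 and exchange iodine for magnesium with i-PrMgCl·LiCl (THF, −40 °C). The 3-magnesiated chromone opens ethylene oxide in the presence of CuI (10 mol %) to give 3-(2-hydroxyethyl)-5,7-bis(methoxymethoxy)-6,8-bis(3-methylbut-2-en-1-yl)-4H-chromen-4-one F2. Oxidation of F2 with Dess–Martin periodinane and NaHCO3 in CH2Cl2 rejoins the route at 9, bypassing steps 4 and 5.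

**Step 9 (with step 10).** Deprotonation may go partly to the γ-position C1' or equilibrate by proton transfer, and electrophilic selenium (PhSeBr, and later the selenenic acid released in step 10) may add to the electron-rich prenyl alkenes. Fallback: set out from 15 and deprotonate with LiN(i-Pr)2 in the presence of Me3SiCl (internal quench, THF, −78 °C) to the silyl dienol ether rac-5,7-bis(methoxymethoxy)-6,8-bis(3-methylbut-2-en-1-yl)-3-[3-(3-methylbut-2-en-1-yl)-4-(trimethylsilyloxy)cyclohexa-2,4-dien-1-yl]-4H-chromen-4-one F3. F3 is then dehydrogenated with Pd(OAc)2 (divalent palladium, 1.0 equiv, MeCN, rt; Saegusa–Ito oxidation). This gives dienone 18 and, after tautomerisation, rejoins the route at 19; exactly one equivalent is used so that no divalent palladium remains to cyclise the new ortho-prenylphenol.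

**Step 11.** Acid-induced cyclisation of a prenyl group onto its neighbouring free phenol (chroman formation) may compete with cleavage of the hindered C7 acetal, which is flanked by two prenyl groups. Fallback: set out from 19 and treat it with Me3SiOSO2CF3 and 2,2'-bipyridyl (CH2Cl2, 0 °C), which exchanges the aryl acetals for silyl ethers under non-protic conditions and also silylates the C4' hydroxyl. This gives 6,8-bis(3-methylbut-2-en-1-yl)-3-[3-(3-methylbut-2-en-1-yl)-4-(trimethylsilyloxy)phenyl]-5,7-bis(trimethylsilyloxy)-4H-chromen-4-one F4; stirring F4 with water (or K2CO3 in MeOH) rejoins the route at 20.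

**Step 1.** Over-alkylation (geminal diprenylation with loss of aromaticity), O-alkylation and incomplete second alkylation are all expected to erode the material throughput. Fallback with full regiocontrol: set out from 1 and brominate both free ring positions (Br2, 2 equiv, AcOH, rt) to 1-(3,5-dibromo-2,4,6-trihydroxyphenyl)ethan-1-one F5. F5 is protected as in step 2 to 1-[3,5-dibromo-2-hydroxy-4,6-bis(methoxymethoxy)phenyl]ethan-1-one F6. Both bromides of F6 are then replaced by Stille coupling with Bu3SnCH2CH=CMe2 (Pd(PPh3)4, DMF, 100 °C), which rejoins the route at 4.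

## Further compounds

F1 | step 8 | (E)-5,7-bis(methoxymethoxy)-6,8-bis(3-methylbut-2-en-1-yl)-3-[2-(morpholin-4-yl)ethenyl]-4H-chromen-4-one | O=c1c(/C=C/N2CCOCC2)coc2c(CC=C(C)C)c(OCOC)c(CC=C(C)C)c(OCOC)c12
F2 | step 5 | 3-(2-hydroxyethyl)-5,7-bis(methoxymethoxy)-6,8-bis(3-methylbut-2-en-1-yl)-4H-chromen-4-one | OCCc1coc2c(CC=C(C)C)c(OCOC)c(CC=C(C)C)c(OCOC)c2c1=O
F3 | step 9 | rac-5,7-bis(methoxymethoxy)-6,8-bis(3-methylbut-2-en-1-yl)-3-[3-(3-methylbut-2-en-1-yl)-4-(trimethylsilyloxy)cyclohexa-2,4-dien-1-yl]-4H-chromen-4-one | C[Si](C)(C)OC1=CCC(c2coc3c(CC=C(C)C)c(OCOC)c(CC=C(C)C)c(OCOC)c3c2=O)C=C1CC=C(C)C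
F4 | step 11 | 6,8-bis(3-methylbut-2-en-1-yl)-3-[3-(3-methylbut-2-en-1-yl)-4-(trimethylsilyloxy)phenyl]-5,7-bis(trimethylsilyloxy)-4H-chromen-4-one | CC(C)=CCc1cc(-c2coc3c(CC=C(C)C)c(O[Si](C)(C)C)c(CC=C(C)C)c(O[Si](C)(C)C)c3c2=O)ccc1O[Si](C)(C)C
F5 | step 1 | 1-(3,5-dibromo-2,4,6-trihydroxyphenyl)ethan-1-one | CC(=O)c1c(O)c(Br)c(O)c(Br)c1O
F6 | step 1 | 1-[3,5-dibromo-2-hydroxy-4,6-bis(methoxymethoxy)phenyl]ethan-1-one | CC(=O)c1c(O)c(Br)c(OCOC)c(Br)c1OCOC
A1 | alternative 1 | rac-2-[1-(tert-butyldimethylsilyloxy)-2-[4-(methoxymethoxy)-3-(3-methylbut-2-en-1-yl)phenyl]ethyl]-5-(methoxymethoxy)-4,6-bis(3-methylbut-2-en-1-yl)-3-(triisopropylsilyloxy)phenol | Oc1c(CC=C(C)C)c(OCOC)c(CC=C(C)C)c(O[Si](C(C)C)(C(C)C)C(C)C)c1C(O[Si](C)(C)C(C)(C)C)Cc1ccc(OCOC)c(CC=C(C)C)c1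
A2 | alternative 1 | rac-3-(methoxymethoxy)-2,4-bis(3-methylbut-2-en-1-yl)cyclobut-2-en-1-one | O=C1C(CC=C(C)C)=C(OCOC)C1CC=C(C)C
A3 | alternative 1 | rac-tert-butyldimethylsilyl 1-[4-(methoxymethoxy)-3-(3-methylbut-2-en-1-yl)phenyl]-4-(triisopropylsilyloxy)but-3-yn-2-yl ether | CC(C)[Si](C(C)C)(C(C)C)OC#CC(O[Si](C)(C)C(C)(C)C)Cc1ccc(OCOC)c(CC=C(C)C)c1
A4 | alternative 2 | 2-methoxy-3-[4-(methoxymethoxy)-3-(3-methylbut-2-en-1-yl)phenyl]-5,7-bis(methoxymethoxy)-6,8-bis(3-methylbut-2-en-1-yl)chroman-4-one, racemic, mixed diastereomers | COCOc1c(CC=C(C)C)c(OCOC)c(CC=C(C)C)c2OC(OC)C(c3ccc(OCOC)c(CC=C(C)C)c3)C(=O)c12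
A5 | alternative 2 | 2-diazo-2-[4-(methoxymethoxy)-3-(3-methylbut-2-en-1-yl)phenyl]-1-[2,4,6-tris(methoxymethoxy)-3,5-bis(3-methylbut-2-en-1-yl)phenyl]ethan-1-one | COCOc1c(CC=C(C)C)c(OCOC)c(CC=C(C)C)c(OCOC)c1C(=O)C(=[N+]=[N-])c1ccc(OCOC)c(CC=C(C)C)c1
A6 | alternative 3 | 2-[4-(methoxymethoxy)-3-(3-methylbut-2-en-1-yl)phenyl]-1-[2,4,6-trihydroxy-3,5-bis(3-methylbut-2-en-1-yl)phenyl]ethan-1-one | O=C(Cc1ccc(OCOC)c(CC=C(C)C)c1)c1c(O)c(CC=C(C)C)c(O)c(CC=C(C)C)c1O
A7 | alternative 3 | methyl 8-[4-(methoxymethoxy)-3-(3-methylbut-2-en-1-yl)phenyl]-2,4-bis(3-methylbut-2-en-1-yl)-3,5,7-trioxooctanoate, mixture of stereoisomers and tautomers | COC(=O)C(CC=C(C)C)C(=O)C(CC=C(C)C)C(=O)CC(=O)Cc1ccc(OCOC)c(CC=C(C)C)c1
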